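Elemane numbering: the cyclohexane is C5–C10. C10 is quaternary and carries methyl C14 and the oxirane C1–C2. C5 carries the acrolein unit C4(=C3H2)–C15HO, C6 the OH, C9 the ester. The γ-lactone is O–C8–C7–C11(=C13H2)–C12.
Enabling feature: two 2-methylene homoallylic alcohol units, C13=C11–C7–C8–O in the lactone ring and C3=C4–C5–C6–OH on the cyclohexane, overlap in the C6–C7 bond. C6 (aldehyde level) and C12 (acid level) are 1,4-related through C7/C11, so both can be stored in one temporary 5-ethoxybutenolide ring (6).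
Key disconnection: C7–C8 and C5–C6 are cut together, giving a double allylboration domino between 6 and the acyclic aldehyde/allylboronate 29. The γ-lactone closes first by an acyl transfer that frees the C6 aldehyde; the cyclohexane closes second. C5–C8 are all set here.
29 comes from aldehyde 23 by vinyllithium addition, copper-catalysed SN2' borylation and direct Swern oxidation of a TES ether. The oxirane ring is made earlier (steps 10 and 11) by iodocarbonate cyclisation, 1,3-syn to the C9 oxygen.
C9 and C10 come from an allene hydroboration/asymmetric allylboration (13 + 10). The 2'S ester comes from the chiral pool. The last step unmasks the C15 aldehyde.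

Key step: step 18

Remark on the chemistry: the target is taken as the open 6-hydroxy-15-aldehyde that is drawn, not as its cyclic hemiacetal. Compound 24 is taken as commercially available. Compound 6 is used as the racemate in excess, because its only stereocentre is destroyed in step 18.

Step 1
Reactants: 1 3,3-diethoxyprop-1-yne
Product: 3 tert-butyl 4,4-diethoxybut-2-ynoate, via lithium acetylide 2 (not isolated)
Conditions: n-BuLi, THF, −78 °C; Boc2O, −78 °C → rt
Reagents that add atoms: di-tert-butyl dicarbonate, CC(C)(C)OC(=O)OC(=O)OC(C)(C)C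
Why: Deprotonation of the terminal alkyne and C-acylation of the acetylide with Boc2O is the standard route to tert-butyl alkynoates, and the acetal is inert to base.

Step 2
Reactants: 3 tert-butyl 4,4-diethoxybut-2-ynoate
Product: 5 tert-butyl (2Z)-4,4-diethoxy-2-[(4,4,5,5-tetramethyl-1,3,2-dioxaborolan-2-yl)methyl]but-2-enoate, via vinylalane 4 (not isolated)
Conditions: iBu2AlH, HMPA, THF, 0 °C; ICH2Bpin, 0 °C → rt
Reagents that add atoms: 2-(iodomethyl)-4,4,5,5-tetramethyl-1,3,2-dioxaborolane, ICB1OC(C)(C)C(C)(C)O1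
Why: Conjugate syn-hydroalumination puts H on C7 and Al on C11 on the same side, and alkylation of the α-alumino enoate with the halomethylboronate (the established entry to 2-alkoxycarbonyl allylboronates) keeps that geometry, so the acetal carbon C6 ends cis to the ester.

Step 3
Reactants: 5 tert-butyl (2Z)-4,4-diethoxy-2-[(pinacolboryl)methyl]but-2-enoate
Product: 6 (±)-5-ethoxy-3-[(4,4,5,5-tetramethyl-1,3,2-dioxaborolan-2-yl)methyl]furan-2(5H)-one
Conditions: TFA, CH2Cl2, 0 °C → rt
Reagents that add atoms: none
Why: Acid removes the tert-butyl group and the cis carboxyl captures the oxocarbenium ion of the acetal (5-exo), which is the usual closure of (Z)-4,4-dialkoxybut-2-enoic acids to 5-alkoxybutenolides; the electron-poor allylboronate should resist protodeboronation.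

Step 4
Reactants: 7 (Z)-but-2-ene-1,4-diol
Product: 8 (Z)-1,4-bis[(triethylsilyl)oxy]but-2-ene
Conditions: Et3SiCl, imidazole, CH2Cl2, 0 °C → rt
Reagents that add atoms: chlorotriethylsilane, CC[Si](Cl)(CC)CC
Why: Standard silylation of two primary alcohols.

Step 5
Reactants: 8 (Z)-1,4-bis[(triethylsilyl)oxy]but-2-ene
Product: 10 [(triethylsilyl)oxy]acetaldehyde (two molecules per molecule of 8), via ozonide 9 (not isolated)
Conditions: O3, CH2Cl2, −78 °C; Me2S, −78 °C → rt
Reagents that add atoms: ozone, [O-][O+]=O
Why: Ozonolysis with reductive work-up cleaves the symmetrical alkene into two molecules of the aldehyde, and silyl ethers are inert.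

Step 6
Reactants: 11 4-chlorobut-2-yn-1-ol
Product: 12 2-methylbuta-2,3-dien-1-ol
Conditions: MeMgBr (2.2 equiv), CuI (10 mol %), Et2O, −30 °C → rt
Reagents that add atoms: methylmagnesium bromide, C[Mg]Br
Why: Copper-catalysed SN2' displacement of a propargylic chloride by a Grignard reagent is the standard synthesis of 1,1-disubstituted allenes.

Step 7
Reactants: 12 2-methylbuta-2,3-dien-1-ol
Product: 13 benzyl 2-methylbuta-2,3-dien-1-yl ether
Conditions: NaH, BnBr, Bu4NI (cat.), THF, 0 °C → rt
Reagents that add atoms: benzyl bromide, BrCc1ccccc1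
Why: Williamson ether synthesis; the allene is inert to these conditions.

Step 8
Reactants: 13 benzyl 2-methylbuta-2,3-dien-1-yl ether; 10 [(triethylsilyl)oxy]acetaldehyde
Product: 16 (2S,3S)-3-[(benzyloxy)methyl]-3-methyl-1-[(triethylsilyl)oxy]pent-4-en-2-ol, via allylborane 14 (not isolated), via borinate 15 (not isolated)
Conditions: (−)-Ipc2BH (from (+)-α-pinene), Et2O, 0 °C; 10, −78 °C; H2O2, pH 7 buffer, MeOH, 0 °C
Reagents that add atoms: none
Why: Kinetic hydroboration of the terminal allene π bond from the side away from CH2OBn gives the (Z)-γ,γ-disubstituted allylborane (allene hydroboration/Brown allylboration), whose Zimmerman–Traxler chair holds CH2OBn axial and so sets C10 relative to C9, while the isopinocampheyl groups direct attack to the Si face of 10 and set C9 as S.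

Step 9
Reactants: 16 (2S,3S)-homoallylic alcohol
Product: 17 tert-butyl (2S,3S)-3-[(benzyloxy)methyl]-3-methyl-1-[(triethylsilyl)oxy]pent-4-en-2-yl carbonate
Conditions: Boc2O, DMAP, MeCN, rt
Reagents that add atoms: di-tert-butyl dicarbonate, CC(C)(C)OC(=O)OC(=O)OC(C)(C)C
Why: DMAP-catalysed carbonate formation on the only free hydroxyl.

Step 10
Reactants: 17 homoallylic tert-butyl carbonate
Product: 18 (4R,5S,6S)-5-[(benzyloxy)methyl]-4-(iodomethyl)-5-methyl-6-{[(triethylsilyl)oxy]methyl}-1,3-dioxan-2-one
Conditions: IBr, toluene, −85 °C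
Reagents that add atoms: iodine monobromide, IBr
Why: In this iodocarbonate cyclisation of a homoallylic tert-butyl carbonate the carbonate carbonyl oxygen opens the iodonium ion 6-exo through a chair with CH2OTES and CH2I equatorial, so the new C1–O bond forms 1,3-syn to C9–O and sets C1 as R.

Step 11
Reactants: 18 cyclic iodocarbonate
Product: 19 (2S,3S)-4-(benzyloxy)-3-methyl-3-[(2R)-oxiran-2-yl]-1-[(triethylsilyl)oxy]butan-2-ol
Conditions: K2CO3, MeOH, 0 °C → rt
Reagents that add atoms: none
Why: Methanolysis of the carbonate frees both oxygens and the C1 alkoxide displaces the neighbouring primary iodide (3-exo-tet epoxide closure) with retention at C1, leaving the C9 hydroxyl free.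

Step 12
Reactants: 19 epoxy alcohol; 20 (S)-2-methylbutanoic anhydride
Product: 21 (2S,3R)-4-(benzyloxy)-3-methyl-3-[(2R)-oxiran-2-yl]-1-[(triethylsilyl)oxy]butan-2-yl (2S)-2-methylbutanoate
Conditions: DMAP, Et3N, CH2Cl2, rt
Reagents that add atoms: none
Why: DMAP-catalysed acylation with the enantiopure anhydride avoids a ketene, so the 2'S centre is carried in unchanged from the chiral pool.

Step 13
Reactants: 21 benzyl ether
Product: 22 (2S,3R)-4-hydroxy-3-methyl-3-[(2R)-oxiran-2-yl]-1-[(triethylsilyl)oxy]butan-2-yl (2S)-2-methylbutanoate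
Conditions: H2 (1 atm), Pd/C, EtOAc, rt
Reagents that add atoms: none
Why: Hydrogenolysis of the benzyl ether; no alkene is present at this stage, and the aliphatic oxirane, the ester and (in EtOAc) the TES ether are inert.

Step 14
Reactants: 22 primary alcohol
Product: 23 (2S,3R)-3-methyl-3-[(2R)-oxiran-2-yl]-4-oxo-1-[(triethylsilyl)oxy]butan-2-yl (2S)-2-methylbutanoate
Conditions: Dess–Martin periodinane, CH2Cl2, 0 °C → rt
Reagents that add atoms: none
Why: Dess–Martin oxidation; the aldehyde has no α-hydrogen, so C10 cannot epimerise.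

Step 15
Reactants: 24 2-bromo-3,3-diethoxyprop-1-ene; 23 aldehyde
Product: 27 (2S,3R)-5-(diethoxymethyl)-4-[(methoxycarbonyl)oxy]-3-methyl-3-[(2R)-oxiran-2-yl]-1-[(triethylsilyl)oxy]hex-5-en-2-yl (2S)-2-methylbutanoate (both epimers at the new carbinol carbon C5), via vinyllithium 25 (not isolated), via lithium alkoxide 26 (not isolated)
Conditions: 24, t-BuLi (2 equiv), Et2O, −78 °C; 23, −78 °C; ClCO2Me, −78 → 0 °C
Reagents that add atoms: methyl chloroformate, COC(=O)Cl
Why: Bromine–lithium exchange gives the α-lithioacrolein acetal, which adds to the aldehyde much faster than to the hindered ester or the oxirane at −78 °C; trapping the alkoxide in the flask forestalls 1,3-acyl migration, and the carbinol centre is erased in step 16.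

Step 16
Reactants: 27 allylic methyl carbonate
Product: 28 (2S,3R,4E)-5-(diethoxymethyl)-3-methyl-3-[(2R)-oxiran-2-yl]-6-(4,4,5,5-tetramethyl-1,3,2-dioxaborolan-2-yl)-1-[(triethylsilyl)oxy]hex-4-en-2-yl (2S)-2-methylbutanoate (CH2Bpin cis to C10)
Conditions: B2pin2, CuCl (5 mol %), Xantphos (5 mol %), KOtBu (10 mol %), THF, rt
Reagents that add atoms: bis(pinacolato)diboron, CC1(C)OB(OC1(C)C)B1OC(C)(C)C(C)(C)O1
Why: In this copper-catalysed γ-selective (SN2') borylation of an allylic carbonate, borylcupration and anti-elimination from the conformer that avoids A(1,2) strain between C10 and CH(OEt)2 should place C10 cis to CH2Bpin, as in SN2' reactions of Baylis–Hillman acetates, and both C5 epimers converge on one alkene.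

Step 17
Reactants: 28 allylboronate TES ether
Product: 29 (2S,3R,4E)-5-(diethoxymethyl)-3-methyl-3-[(2R)-oxiran-2-yl]-1-oxo-6-(4,4,5,5-tetramethyl-1,3,2-dioxaborolan-2-yl)hex-4-en-2-yl (2S)-2-methylbutanoate
Conditions: (COCl)2, DMSO, CH2Cl2, −78 → −40 °C; Et3N, −78 → 0 °C; used at once
Reagents that add atoms: none
Why: Swern conditions turn primary triethylsilyl ethers directly into aldehydes, so no free C8 alcohol that could accept the neighbouring acyl group is formed, and the acetal, the oxirane and the hindered allylboronate should be inert at low temperature.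

Step 18
Reactants: 29 aldehyde/allylboronate; 6 (±)-5-ethoxy-3-[(pinacolboryl)methyl]furan-2(5H)-one
Product: 33 15,15-diethyl acetal of the target (1R,5R,6S,7S,8R,9S,10R,2'S), via boronate adduct 30 (not isolated), via lactone aldehyde 31 (not isolated), via cyclised borate 32 (not isolated)
Conditions: 29 (0.05 M in toluene) added over 10 h to 6 (3 equiv, 1 M in toluene), 4 Å MS, 70 °C, then 12 h; pH 7 buffer
Reagents that add atoms: none
Why: Proposed new method: the butenolide ring of 6 ties C6 to C12 and so fixes the (E)-crotyl-type geometry of this 2-alkoxycarbonyl allylboronate, whose Zimmerman–Traxler chair addition to the α-acyloxy aldehyde 29 makes C7–C8 with the 7,8-anti (later trans-lactone) relationship, while the Cornforth/polar Felkin–Anh arrangement of the C9–O bond, with the bulky C10 turned away from the reagent, selects the aldehyde face and gives the 8,9-anti pair (30). The C8–O–B oxygen then attacks the acylal carbonyl C12 (5-exo-trig), which closes the γ-lactone, opens the temporary ring and lets the hemiacetal borate collapse to EtOBpin and the C6 aldehyde 31, so the acetal centre of racemic 6 is erased and every molecule of 6 that reacts feeds the same aldehyde. The aldehyde is trapped by the internal allylboronate (6-exo-trig at C6=O, SE2' at C5) through a chair–chair transition state in which the trans-lactone holds the C7 and C8 substituents equatorial; because CH2Bpin is cis to C10 ((Z)-crotyl type), C10 is axial and C7 equatorial on the boron chair, which forces the C5/C6 syn pair with the C4 branch equatorial and the C6 oxygen axial, whereas the other syn pair would need C7 axial on the boron chair. The closest known reaction types are the thermal allylboration–lactonisation of 2-alkoxycarbonyl allylboronates, the allylation of aldehydes with 3-(bromomethyl)furan-2(5H)-one followed by translactonisation, and the intramolecular allylboration of ω-oxo allylboronates to 2-alkenylcyclohexanols with (Z)-to-cis fidelity; what is new is their coupling through an aldehyde-releasing acyl transfer. The step needs 29 to react with 6 and not with itself, and 31 to cyclise rather than meet a second molecule of 6: the first is secured by the neopentylic γ-carbon C5 of 29 and by its slow addition into excess 6, the second by the low nucleophilicity of 6 set against an intramolecular six-ring closure.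

Step 19
Reactants: 33 diethyl acetal
Product: 34 CNP0510523.1 (1R,5R,6S,7S,8R,9S,10R,2'S)
Conditions: PPTS (cat.), acetone/H2O, rt
Reagents that add atoms: water, O
Why: Mild acid hydrolysis of an acrolein-type acetal, which ionises much more readily than the neopentylic monosubstituted oxirane opens, gives the conjugated C15 aldehyde without touching any stereocentre.

Compound list
1 | 3,3-diethoxyprop-1-yne | C#CC(OCC)OCC | starting material
2 | lithium 3,3-diethoxyprop-1-yn-1-ide | [Li]C#CC(OCC)OCC | intermediate
3 | tert-butyl 4,4-diethoxybut-2-ynoate | CCOC(OCC)C#CC(=O)OC(C)(C)C | intermediate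
4 | tert-butyl (E)-2-(diisobutylalumanyl)-4,4-diethoxybut-2-enoate | CCOC(OCC)/C=C(\C(=O)OC(C)(C)C)[Al](CC(C)C)CC(C)C | intermediate
5 | tert-butyl (2Z)-4,4-diethoxy-2-[(pinacolboryl)methyl]but-2-enoate | CCOC(OCC)/C=C(\C(=O)OC(C)(C)C)CB1OC(C)(C)C(C)(C)O1 | intermediate
6 | (±)-5-ethoxy-3-[(pinacolboryl)methyl]furan-2(5H)-one | CCOC1C=C(CB2OC(C)(C)C(C)(C)O2)C(=O)O1 | intermediate
7 | (Z)-but-2-ene-1,4-diol | OC/C=C\CO | starting material
8 | (Z)-1,4-bis[(triethylsilyl)oxy]but-2-ene | CC[Si](CC)(CC)OC/C=C\CO[Si](CC)(CC)CC | intermediate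
9 | 3,5-bis{[(triethylsilyl)oxy]methyl}-1,2,4-trioxolane | CC[Si](CC)(CC)OCC1OOC(CO[Si](CC)(CC)CC)O1 | intermediate
10 | [(triethylsilyl)oxy]acetaldehyde | CC[Si](CC)(CC)OCC=O | intermediate
11 | 4-chlorobut-2-yn-1-ol | OCC#CCCl | starting material
12 | 2-methylbuta-2,3-dien-1-ol | C=C=C(C)CO | intermediate
13 | benzyl 2-methylbuta-2,3-dien-1-yl ether | C=C=C(C)COCc1ccccc1 | intermediate
14 | [(2Z)-4-(benzyloxy)-3-methylbut-2-en-1-yl]bis(isopinocampheyl)borane | C(/C=C(\COCc1ccccc1)C)B([C@@H]2C[C@@H]3C[C@H]([C@H]2C)C3(C)C)[C@@H]2C[C@@H]3C[C@H]([C@H]2C)C3(C)C | intermediate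
15 | bis(isopinocampheyl)borinate of 16 | c1ccccc1COC[C@](C)(C=C)[C@@H](CO[Si](CC)(CC)CC)OB([C@@H]2C[C@@H]3C[C@H]([C@H]2C)C3(C)C)[C@@H]2C[C@@H]3C[C@H]([C@H]2C)C3(C)C | intermediate
16 | (2S,3S)-3-[(benzyloxy)methyl]-3-methyl-1-[(triethylsilyl)oxy]pent-4-en-2-ol | c1ccccc1COC[C@](C)(C=C)[C@H](O)CO[Si](CC)(CC)CC | intermediate
17 | tert-butyl carbonate of 16 | c1ccccc1COC[C@](C)(C=C)[C@H](OC(=O)OC(C)(C)C)CO[Si](CC)(CC)CC | intermediate
18 | (4R,5S,6S)-5-[(benzyloxy)methyl]-4-(iodomethyl)-5-methyl-6-{[(triethylsilyl)oxy]methyl}-1,3-dioxan-2-one | c1ccccc1COC[C@]2(C)[C@H](CI)OC(=O)O[C@@H]2CO[Si](CC)(CC)CC | intermediate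
19 | (2S,3S)-4-(benzyloxy)-3-methyl-3-[(2R)-oxiran-2-yl]-1-[(triethylsilyl)oxy]butan-2-ol | c1ccccc1COC[C@](C)([C@@H]2CO2)[C@H](O)CO[Si](CC)(CC)CC | intermediate
20 | (S)-2-methylbutanoic anhydride | CC[C@H](C)C(=O)OC(=O)[C@@H](C)CC | starting material
21 | (2S,3R)-4-(benzyloxy)-3-methyl-3-[(2R)-oxiran-2-yl]-1-[(triethylsilyl)oxy]butan-2-yl (2S)-2-methylbutanoate | c1ccccc1COC[C@](C)([C@@H]2CO2)[C@@H](CO[Si](CC)(CC)CC)OC(=O)[C@@H](C)CC | intermediate
22 | (2S,3R)-4-hydroxy-3-methyl-3-[(2R)-oxiran-2-yl]-1-[(triethylsilyl)oxy]butan-2-yl (2S)-2-methylbutanoate | OC[C@](C)([C@@H]1CO1)[C@@H](CO[Si](CC)(CC)CC)OC(=O)[C@@H](C)CC | intermediate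
23 | (2S,3R)-3-methyl-3-[(2R)-oxiran-2-yl]-4-oxo-1-[(triethylsilyl)oxy]butan-2-yl (2S)-2-methylbutanoate | O=C[C@](C)([C@@H]1CO1)[C@@H](CO[Si](CC)(CC)CC)OC(=O)[C@@H](C)CC | intermediate
24 | 2-bromo-3,3-diethoxyprop-1-ene | C=C(Br)C(OCC)OCC | starting material
25 | (3,3-diethoxyprop-1-en-2-yl)lithium | [Li]C(=C)C(OCC)OCC | intermediate
26 | lithium alkoxide from 25 and 23 (C5 epimers) | C=C(C(OCC)OCC)C(O[Li])[C@](C)([C@@H]1CO1)[C@@H](CO[Si](CC)(CC)CC)OC(=O)[C@@H](C)CC | intermediate
27 | allylic methyl carbonate (C5 epimers) | C=C(C(OCC)OCC)C(OC(=O)OC)[C@](C)([C@@H]1CO1)[C@@H](CO[Si](CC)(CC)CC)OC(=O)[C@@H](C)CC | intermediate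
28 | (4E)-allylboronate TES ether, CH2Bpin cis to C10 | CCOC(OCC)/C(CB1OC(C)(C)C(C)(C)O1)=C/[C@](C)([C@@H]1CO1)[C@@H](CO[Si](CC)(CC)CC)OC(=O)[C@@H](C)CC | intermediate
29 | (4E)-allylboronate aldehyde (key-step precursor) | CCOC(OCC)/C(CB1OC(C)(C)C(C)(C)O1)=C/[C@](C)([C@@H]1CO1)[C@@H](C=O)OC(=O)[C@@H](C)CC | intermediate
30 | first allylboration adduct: C8–OBpin, 5-ethoxy-3-methylenebutyrolactone on C7 (C6 unassigned) | C=C1C(=O)OC(OCC)[C@H]1[C@@H](OB2OC(C)(C)C(C)(C)O2)[C@@H](OC(=O)[C@@H](C)CC)[C@@](C)([C@@H]2CO2)/C=C(/C(OCC)OCC)CB2OC(C)(C)C(C)(C)O2 | intermediate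
31 | trans-α-methylene-γ-lactone with C7 formyl group and intact allylboronate | C=C1C(=O)O[C@H]([C@@H]1C=O)[C@@H](OC(=O)[C@@H](C)CC)[C@@](C)([C@@H]2CO2)/C=C(/C(OCC)OCC)CB2OC(C)(C)C(C)(C)O2 | intermediate
32 | C6–OBpin borate of 33 | C=C1C(=O)O[C@@H]2[C@@H]1[C@@H](OB3OC(C)(C)C(C)(C)O3)[C@@H](C(=C)C(OCC)OCC)[C@](C)([C@@H]1CO1)[C@@H]2OC(=O)[C@@H](C)CC | intermediate
33 | 15,15-diethyl acetal of the target | C=C1C(=O)O[C@@H]2[C@@H]1[C@@H](O)[C@@H](C(=C)C(OCC)OCC)[C@](C)([C@@H]1CO1)[C@@H]2OC(=O)[C@@H](C)CC | intermediate
34 | CNP0510523.1 | C=C1C(=O)O[C@@H]2[C@@H]1[C@@H](O)[C@@H](C(=C)C=O)[C@](C)([C@@H]1CO1)[C@@H]2OC(=O)[C@@H](C)CC | target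

Total step count: 19.
Longest linear sequence: 14 steps (steps 6–19, from 4-chlorobut-2-yn-1-ol).

Steps most likely to fail

1. Step 18 (Proposed new method). The acyl transfer that should free the C6 aldehyde may stall at the stage of the first adduct. Alternatively, 29 may be consumed by allylboration of its own aldehyde before 6 engages. The fallback uses known chemistry, sets out from 29 and comes back at 31.
 - 29 is heated in toluene with the open-chain reagent methyl (2Z)-2-[(pinacolboryl)methyl]-4-[(triethylsilyl)oxy]but-2-enoate F1. F1 is made as 5 was, from methyl 4-[(triethylsilyl)oxy]but-2-ynoate with iBu2AlH/HMPA and ICH2Bpin.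
 - The established allylboration–lactonisation of 2-alkoxycarbonyl allylboronates should give the trans-lactone silyl ether F2, which carries C6 at the alcohol level.
 - Direct Swern oxidation of its primary TES ether, as in step 17, gives the lactone aldehyde 31. This closes by the known intramolecular allylboration to 32 and 33.

2. Step 16. Control of the double-bond geometry may be lost, with C10 ending trans to CH2Bpin, and the borylcopper species may attack the oxirane. The fallback sets out from 23 and comes back at 28.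
 - Addition of 25 with a protic quench gives the allylic alcohol F3, which is acetylated (Ac2O, DMAP) to the allylic acetate F4.
 - Miyaura borylation with B2pin2 and Pd2(dba)3 in DMSO starts from zerovalent palladium and runs through a π-allyl complex.
 - The syn/anti equilibration of that complex should place C10 next to the smaller CH2 terminus under thermodynamic control, and no nucleophilic boryl metal is present.

3. Step 8. The (Z)-geometry of the allylborane may erode through incomplete facial selection in the hydroboration or through a 1,3-boratropic shift, which would scramble C10 relative to C9.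

Further compounds
F1 | step 18 | methyl (2Z)-2-[(pinacolboryl)methyl]-4-[(triethylsilyl)oxy]but-2-enoate | CC[Si](CC)(CC)OC/C=C(\C(=O)OC)CB1OC(C)(C)C(C)(C)O1
F2 | step 18 | trans-α-methylene-γ-lactone with C7 CH2OTES group and intact allylboronate | C=C1C(=O)O[C@H]([C@@H]1CO[Si](CC)(CC)CC)[C@@H](OC(=O)[C@@H](C)CC)[C@@](C)([C@@H]2CO2)/C=C(/C(OCC)OCC)CB2OC(C)(C)C(C)(C)O2
F3 | step 16 | allylic alcohol from 25 and 23 (C5 epimers) | C=C(C(OCC)OCC)C(O)[C@](C)([C@@H]1CO1)[C@@H](CO[Si](CC)(CC)CC)OC(=O)[C@@H](C)CC
F4 | step 16 | allylic acetate of F3 (C5 epimers) | C=C(C(OCC)OCC)C(OC(C)=O)[C@](C)([C@@H]1CO1)[C@@H](CO[Si](CC)(CC)CC)OC(=O)[C@@H](C)CC
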